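**Retrosynthetic overview**

- Numbering: the heptan-3-one chain runs from C1 (benzylic CH2 on the syringyl ring) over the C3 carbonyl to C7 (benzylic CH2 on the catechol ring). The enabling feature is the C3 ketone with its unbranched α,β,γ-carbons C4–C5–C6: these three carbons can be folded into a cyclopropane ring bonded to the C3 carbonyl, which turns C6 into a homo-Michael acceptor.
- Key disconnection C6–C7: nickel-catalysed ring-opening cross-coupling of a cyclopropyl ketone with a benzylic zinc reagent. One operation forms C6–C7 and opens the three-membered ring into the C4–C6 chain; only a silyl enol ether remains to be hydrolysed.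
- The cyclopropyl ketone comes from O-benzylsyringaldehyde and cyclopropyl methyl ketone (Claisen–Schmidt condensation forming C1–C2, then C=C hydrogenation). The zinc reagent comes from 3,4-bis(benzyloxy)benzyl chloride by zinc insertion.
- Rings: both benzene rings and the cyclopropane are bought and no ring is formed. The cyclopropane is the only temporary ring and is consumed in the key step. The three benzyl ethers are removed together in the last step.

Key step: step 5

Remark: the target is achiral; the only stereo-elements on the way are alkene geometries, which are erased later.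

**Route**

Step 1
Reactants: 1 syringaldehyde (4-hydroxy-3,5-dimethoxybenzaldehyde)
Product: 2 4-(benzyloxy)-3,5-dimethoxybenzaldehyde
Conditions: BnBr (1.1 equiv), K2CO3 (1.5 equiv), DMF, 60 °C
Reagents that add atoms: benzyl bromide, BrCc1ccccc1
Why: Williamson ether synthesis: the phenoxide is the only nucleophile and is O-benzylated by SN2, while the aldehyde is inert under these conditions.

Step 2
Reactants: 2 4-(benzyloxy)-3,5-dimethoxybenzaldehyde; 3 cyclopropyl methyl ketone (1-cyclopropylethan-1-one)
Product: 5 (E)-3-[4-(benzyloxy)-3,5-dimethoxyphenyl]-1-cyclopropylprop-2-en-1-one, via aldol adduct 4 (not isolated)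
Conditions: 3 (1.5 equiv), aq. NaOH (0.3 equiv), EtOH, rt
Reagents that add atoms: none
Why: Claisen–Schmidt (crossed aldol) condensation: the aldehyde cannot enolise and the ketone enolises only at its methyl group, so aldol adduct 4 forms and dehydrates by E1cB to the conjugated enone in its thermodynamically favoured E geometry.

Step 3
Reactants: 5 (E)-3-[4-(benzyloxy)-3,5-dimethoxyphenyl]-1-cyclopropylprop-2-en-1-one
Product: 6 3-[4-(benzyloxy)-3,5-dimethoxyphenyl]-1-cyclopropylpropan-1-one
Conditions: H2 (4 atm), RhCl(PPh3)3 (5 mol %), toluene/EtOH 1:1, 40 °C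
Reagents that add atoms: none
Why: Homogeneous rhodium-catalysed hydrogenation saturates the enone C=C and, unlike heterogeneous palladium, should neither hydrogenolyse the aryl benzyl ether nor open the cyclopropyl ketone or reduce the carbonyl.

Step 4
Reactants: 7 3,4-bis(benzyloxy)benzyl chloride [1,2-bis(benzyloxy)-4-(chloromethyl)benzene]
Product: 8 [3,4-bis(benzyloxy)phenyl]methylzinc chloride (THF solution, titrated and used as such)
Conditions: Zn dust (1.5 equiv, activated), LiCl (1.5 equiv), THF, 25 °C
Reagents that add atoms: zinc, [Zn]
Why: LiCl-promoted oxidative insertion of zinc into a benzylic C–Cl bond is a standard preparation of benzylic zinc chlorides that tolerates aryl ethers; LiCl takes the organozinc off the metal surface and so keeps Wurtz coupling low.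

Step 5
Reactants: 6 3-[4-(benzyloxy)-3,5-dimethoxyphenyl]-1-cyclopropylpropan-1-one; 8 [3,4-bis(benzyloxy)phenyl]methylzinc chloride
Product: 10 1-[4-(benzyloxy)-3,5-dimethoxyphenyl]-7-[3,4-bis(benzyloxy)phenyl]heptan-3-one, via trimethylsilyl enol ether 9 (not isolated)
Conditions: NiCl2·dme (10 mol %), 2,2′:6′,2″-terpyridine (10 mol %), TMSCl (1.5 equiv), 8 (1.5 equiv, slow addition), THF/NMP, rt; then 1 M HCl, THF
Reagents that add atoms: none
Why: A reduced terpyridine–nickel(I) species, helped by O-silylation of the carbonyl by TMSCl, should cleave one of the two equivalent C4–CH2 bonds of the carbonyl-conjugated cyclopropane in a concerted asynchronous ring opening, giving a nickel alkyl at C6 that carries the Z-silyl enol ether; transmetalation with benzylic zinc reagent 8 and C(sp3)–C(sp3) reductive elimination then form C6–C7, and acidic work-up hydrolyses enol ether 9 to ketone 10. The closest known reaction type is the terpyridine–nickel-catalysed ring-opening cross-coupling of cyclopropyl ketones with organozinc reagents and TMSCl to γ-substituted silyl enol ethers, a net homo-conjugate addition in which the benzylic zinc reagent here takes the place of the alkylzinc reagents. No ring is closed (the cyclopropane is opened) and no stereocentre is formed. The step needs cleavage of a ring bond next to the carbonyl, which conjugation with the ketone secures and which the symmetry of the unsubstituted ring makes constitutionally unambiguous, and attack at C6 instead of 1,2-addition, which the low carbonyl reactivity of organozinc reagents secures. Cross-coupling must also outrun benzyl homocoupling and β-hydride elimination of the nickel alkyl; slow addition of 8 and the tridentate terpyridine ligand are meant to secure this.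

Step 6
Reactants: 10 1-[4-(benzyloxy)-3,5-dimethoxyphenyl]-7-[3,4-bis(benzyloxy)phenyl]heptan-3-one
Product: 11 7-(3,4-dihydroxyphenyl)-1-(4-hydroxy-3,5-dimethoxyphenyl)heptan-3-one
Conditions: H2 (1 atm), 10% Pd/C, EtOAc/EtOH 1:1, rt; filtration and concentration under argon
Reagents that add atoms: none
Why: Catalytic hydrogenolysis cleaves the three aryl benzyl ethers over palladium; the dialkyl ketone and the aryl methyl ethers are inert at 1 atm and room temperature, and air is excluded on work-up to protect the catechol.

**Compound list**

1 | syringaldehyde (4-hydroxy-3,5-dimethoxybenzaldehyde) | COc1cc(C=O)cc(OC)c1O | starting material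
2 | 4-(benzyloxy)-3,5-dimethoxybenzaldehyde | COc1cc(C=O)cc(OC)c1OCc1ccccc1 | intermediate
3 | cyclopropyl methyl ketone (1-cyclopropylethan-1-one) | CC(=O)C1CC1 | starting material
4 | 3-[4-(benzyloxy)-3,5-dimethoxyphenyl]-1-cyclopropyl-3-hydroxypropan-1-one (racemic aldol adduct, not isolated) | COc1cc(C(O)CC(=O)C2CC2)cc(OC)c1OCc1ccccc1 | intermediate
5 | (E)-3-[4-(benzyloxy)-3,5-dimethoxyphenyl]-1-cyclopropylprop-2-en-1-one | COc1cc(/C=C/C(=O)C2CC2)cc(OC)c1OCc1ccccc1 | intermediate
6 | 3-[4-(benzyloxy)-3,5-dimethoxyphenyl]-1-cyclopropylpropan-1-one | COc1cc(CCC(=O)C2CC2)cc(OC)c1OCc1ccccc1 | intermediate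
7 | 3,4-bis(benzyloxy)benzyl chloride [1,2-bis(benzyloxy)-4-(chloromethyl)benzene] | ClCc1ccc(OCc2ccccc2)c(OCc2ccccc2)c1 | starting material
8 | [3,4-bis(benzyloxy)phenyl]methylzinc chloride | Cl[Zn]Cc1ccc(OCc2ccccc2)c(OCc2ccccc2)c1 | intermediate
9 | {[(3Z)-1-[4-(benzyloxy)-3,5-dimethoxyphenyl]-7-[3,4-bis(benzyloxy)phenyl]hept-3-en-3-yl]oxy}trimethylsilane (silyl enol ether, not isolated) | COc1cc(CC/C(O[Si](C)(C)C)=C/CCCc2ccc(OCc3ccccc3)c(OCc3ccccc3)c2)cc(OC)c1OCc1ccccc1 | intermediate
10 | 1-[4-(benzyloxy)-3,5-dimethoxyphenyl]-7-[3,4-bis(benzyloxy)phenyl]heptan-3-one | COc1cc(CCC(=O)CCCCc2ccc(OCc3ccccc3)c(OCc3ccccc3)c2)cc(OC)c1OCc1ccccc1 | intermediate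
11 | 7-(3,4-dihydroxyphenyl)-1-(4-hydroxy-3,5-dimethoxyphenyl)heptan-3-one | COc1cc(CCC(=O)CCCCc2ccc(O)c(O)c2)cc(OC)c1O | target

**Step count and risks**

Total step count: 6. Longest linear sequence: 5 steps (steps 1, 2, 3, 5, 6); step 4 is a one-step branch.

Steps most likely to fail:

Step 5. The C–C activation of a cyclopropyl ketone that carries no aryl group on the carbonyl may be slow, so that homocoupling or protonation of the benzylic zinc reagent uses it up before cross-coupling. The fallback forms the same C6–C7 bond as an alkene by metathesis. It sets out from 2: Claisen–Schmidt condensation with commercial hex-5-en-2-one (aq. NaOH, EtOH; condensation is expected at the methyl group) should give (E)-1-[4-(benzyloxy)-3,5-dimethoxyphenyl]hepta-1,6-dien-3-one F1. Commercial 3,4-bis(benzyloxy)benzaldehyde is methylenated by a Wittig reaction (methyltriphenylphosphonium bromide, KOtBu, THF) to 3,4-bis(benzyloxy)styrene F2. Olefin cross-metathesis of the terminal alkene of F1 with excess F2 [(H2IMes)(PCy3)Cl2Ru=CHPh, CH2Cl2, 40 °C] should give (1E,6E)-1-[4-(benzyloxy)-3,5-dimethoxyphenyl]-7-[3,4-bis(benzyloxy)phenyl]hepta-1,6-dien-3-one F3; the aryl-conjugated enone alkene is not expected to take part. Hydrogenation over Pd/C (H2, EtOAc/EtOH) then saturates both alkenes and removes the three benzyl groups, so the fallback comes back to the route at 11.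

Step 4. Wurtz-type homocoupling of the electron-rich benzylic chloride on the zinc surface, or incomplete insertion, would give a weak or impure reagent solution. The fallback does not use oxidative insertion of zinc. It sets out from 7: magnesium turnings with LiCl and ZnCl2 in THF at rt generate [3,4-bis(benzyloxy)phenyl]methylmagnesium chloride F4, which is transmetalated by the zinc chloride as it forms, so that its stationary concentration stays low. The fallback comes back to the route at 8.

Step 3. Hydrogen uptake by the aryl-conjugated trans-enone may be slow with the homogeneous rhodium catalyst, which could decay before conversion is complete. The fallback avoids a separate alkene reduction. It sets out from 2: reduction (NaBH4, MeOH, 0 °C) gives [4-(benzyloxy)-3,5-dimethoxyphenyl]methanol F5. Hydrogen-borrowing α-alkylation of excess 3 with this alcohol ([Cp*IrCl2]2 cat., KOH cat., toluene, 110 °C) dehydrogenates the alcohol to 2, condenses it to 5 in the flask and returns the borrowed hydrogen to the C=C bond. The fallback comes back to the route at 6.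

**Further compounds**

F1 | step 5 | (E)-1-[4-(benzyloxy)-3,5-dimethoxyphenyl]hepta-1,6-dien-3-one | COc1cc(/C=C/C(=O)CCC=C)cc(OC)c1OCc1ccccc1
F2 | step 5 | 3,4-bis(benzyloxy)styrene [1,2-bis(benzyloxy)-4-ethenylbenzene] | C=Cc1ccc(OCc2ccccc2)c(OCc2ccccc2)c1
F3 | step 5 | (1E,6E)-1-[4-(benzyloxy)-3,5-dimethoxyphenyl]-7-[3,4-bis(benzyloxy)phenyl]hepta-1,6-dien-3-one | COc1cc(/C=C/C(=O)CC/C=C/c2ccc(OCc3ccccc3)c(OCc3ccccc3)c2)cc(OC)c1OCc1ccccc1
F4 | step 4 | [3,4-bis(benzyloxy)phenyl]methylmagnesium chloride | Cl[Mg]Cc1ccc(OCc2ccccc2)c(OCc2ccccc2)c1
F5 | step 3 | [4-(benzyloxy)-3,5-dimethoxyphenyl]methanol | COc1cc(CO)cc(OC)c1OCc1ccccc1
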